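The flask held 0.050 M of each substrate hand, and 0.0600 M of the single-handed partner was fed in over 15 s. I had followed it to 40.0 s as the dawn run, and for the next run I had to choose between more time and more partner.

| flask | left-handed substrate | right-handed substrate | partner | remark | time |
|---|---|---|---|---|---|
| dawn | 0.050 M | 0.050 M | 0.060 M (fed, over 15 s) | the very flask that is asked about, followed so far; the fed solution adds 0.10 times the starting volume |  |
| winter | 0.10 M | 0.10 M | 0.060 M (fed, over 15 s) | run made earlier; the fed solution adds 0.10 times the starting volume |  |
| flask | 0.050 M | 0.050 M | 0.0600 M (fed, over 15 s) | the fed solution adds 0.10 times the starting volume | 4.0 min |

- dawn (time / s: left-handed product / %, right-handed product / %): 10.0: 11.3, 4.0; 15.0: 18.3, 8.8; 30.0: 23.8, 13.1; 40.0: 24.0, 11.5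
- winter (time / s: left-handed product / %, right-handed product / %): 12.0: 10.9, 4.6; 30.0: 16.0, 7.0; 60.0: 15.5, 7.6; 90.0: 16.6, 7.8

(standard deviation of a reading: 0.5 percentage points)

- partner is single-handed; left-handed substrate and right-handed substrate are mirror images of each other, charged as a racemate, each of them at the stated concentration
- charges are per starting volume, the dose included; the dosed solution carries all of it
- the numbers in the tables scatter by 0.5 percentage points (one standard deviation)
- steps that have been proposed: partner -> decomposed reagent; partner + left-handed substrate -> left-handed product; partner + right-handed substrate -> right-handed product; 2 partner -> homo dimer
- the handed part of partner does not stay in what it makes, so the products of the two hands are mirror images too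

* amount of left-handed product in the flask at 4.0 min, in percent of the left-handed substrate and right-handed substrate together charged
* amount of right-handed product in the flask at 4.0 min, in percent of the left-handed substrate and right-handed substrate together charged
* amount of left-handed substrate in the flask at 4.0 min, in percent of the left-handed substrate and right-handed substrate together charged

Time looked useless. In this flask the left-handed product moved by 0.2 percentage points between 30.0 s and 40.0 s, against a scatter of 0.5 points, and the winter run, with twice the substrate, went from 16.0% at 30.0 s to 16.6% at 90.0 s. So I took the plateau for 4.0 min, using the mean of the last two readings: 23.9% left-handed product and 12.3% right-handed, which leaves 26.1% left-handed substrate, since each product takes one substrate.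

That left the partner. Each hand meets the same partner in its own step, so however the partner's concentration runs, the logarithms of the two remaining fractions keep a constant ratio, the selectivity factor. This flask reads 2.30, and the winter run reads 2.39. Partner lost to decomposition or dimer changes how far a flask travels along that curve, but not the curve. So I chose more partner: the left-handed fraction remaining should be the right-handed fraction raised to that factor.

The forecast, “perhaps with a small tail still to come”, gave 24.3%, 12.5% and 25.7%. The flask gave 24.1%, 12.5% and 25.9%.

    partner → decomposed reagent (k = 0.0770 s⁻¹)
    partner + left-handed substrate → left-handed product (k = 2.50 M⁻¹ s⁻¹)
    partner + right-handed substrate → right-handed product (k = 1.10 M⁻¹ s⁻¹)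
    2 partner → homo dimer (k = 0.260 M⁻¹ s⁻¹)

This flask kept 75% of its right-handed substrate charge, and raising that to 2.30 gives 51.6%, beside the 52% it kept of the left-handed. The neighbour flask changed one setting, with 0.10 M of partner, and reached 34.9% left-handed and 20.4% right-handed product at the same time. It kept 59% of its right-handed substrate, so the same curve gives 29.7% for the left-handed, and that flask kept 30%.

The readings were computed for substances that don't exist; the scatter is artificial.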